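The earlier runs and the new flask are calculated with constants of no real substance.

The target was the business of this short meeting: how much of it stands in the flask at the asked time, and how much substrate has reacted by then.

| setting | dawn | summer | flask |
|---|---|---|---|
| substrate | 0.27 M | 0.60 M | 0.40 M |
| reagent in the second phase | 0.28 M | 0.28 M | 0.280 M |
| remark | run made earlier | run made earlier |  |
| time |  |  | 8.0 d |
| volume of the second phase over the first |  |  | 1.0 |

| run | time / d | target / % | substrate / % |
|---|---|---|---|
| dawn | 0.500 | 4.3 | 92.7 |
| dawn | 1.04 | 12.9 | 84.7 |
| dawn | 1.67 | 16.2 | 77.4 |
| dawn | 3.00 | 19.8 | 67.6 |
| dawn | 6.00 | 22.1 | 57.9 |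
| summer | 1.25 | 10.6 | 86.2 |
| summer | 2.50 | 16.2 | 82.3 |
| summer | 4.00 | 19.8 | 73.7 |
| summer | 5.00 | 19.8 | 73.6 |
| summer | 6.00 | 18.1 | 73.7 |

(each reading ± 1 percentage point)

- in the second phase: reagent in the second phase; everything else is in the first
- charges count per volume of the first phase; a concentration in a rate is the amount of a species over the volume of its own phase; every rate counts per litre of the first phase
- the earlier runs hold the two phases in the same ratio of volumes as the flask asked about

- the target standing at 8.0 d, as a percentage of the substrate charged
- part of the substrate charged that has reacted at 8.0 d

The chemist of the summer run reported that its substrate fell to 82.3% by 2.50 d and to 73.7% by 4.00 d, and still read 73.7% at 6.00 d. The chemist of the dawn run objected that dawn's substrate was still falling at its last reading, 57.9%. Both runs hold the same charge of reagent in the second phase as the flask.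

I proposed counting half-lives. In the summer run the gap between substrate and its final reading shrank from 26 percentage points to 8.6 points in 2.50 d, which gives 1.55 d. This stall half-life, the time in which the gap to the stall halves, I took as the clock of the reagent in the second phase, an assumption that the meeting let stand. The flask's time is longer than this clock: it counts 5.16 half-lives, which should leave 2.80% of that reagent's own charge. My count yields a time and a remainder, not a yield.

The forecast, made from these runs, judged that the stall “looks like reagent exhaustion” and gave 20% target with 36% of the substrate reacted.

The flask gives 20.8% target, with 36.7% of the substrate reacted. What runs in it is this: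

    reagent in the reaction phase + target → over-reacted product (k = 0.560 M⁻¹ h⁻¹)
    reagent in the reaction phase ⇌ reagent in the second phase, rate k2*([reagent in the reaction phase] - [reagent in the second phase]/K2) per volume of the first phase (partition coefficient = 2.10, kL = 0.0680 h⁻¹)
    2 reagent in the reaction phase → homo dimer (k = 0.790 M⁻¹ h⁻¹)
    substrate + reagent in the reaction phase → target (k = 0.220 M⁻¹ h⁻¹)

In the flask at 8.00 d, the half-life of substrate by its turning into target is 97 d, longer than the 8.0 d of the run and up from 5.4 d at 1.23 d, while the reagent in the second phase, the limiting reagent here, stands at 2.30% of its own charge where the count gave 2.80%. The same charges read at 5.0 d count 3.23 half-lives, which gives 10.7%, and they hold 8.62% of that charge.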